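**Retrosynthetic overview**
1. Target 29 ⇒ tertiary alcohol 28 (late dehydration to the isopropenyl group; senecioate on O-9 and angelate on O-3 put on one after the other) ⇒ silyl-differentiated aldol 21.
2. 21 ⇒ C7–C11 aldol of the C7 enolate of 9β-silyloxy ketone 18 with acetone; 9β-oxygen ⇒ Rubottom oxidation of cis-decalone 13; 10β-H ⇒ hydrogenation of enone 12.
3. Ring A of 12 (3α-O, 4β-CH3) ⇒ C4 ketone of (S)-Wieland–Miescher ketone 5 via enol triflate, methyl coupling and α-face hydroboration (enone masked as dithiolane).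
4. Key C–C bond (C5–C6): intermolecular Michael addition of 2-methylcyclohexane-1,3-dione 1 to methyl vinyl ketone 2; the L-proline aldol condensation then sets C5.
5. Ring order: ring A comes with 1, ring B is closed second (Robinson annulation); no further ring is formed.

Assumption: the SMILES is read as (3R,4R,5R,7R,9R,10S) in eremophilane numbering (ring A = C1–C5/C10, ring B = C5–C10, CH3-14 on C5, CH3-15 on C4, side chain C11–C13 on C7); β is the face of CH3-14, and intermediates without C11–C13 are named as 11,12,13-trinoreremophilanes.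

**Route**

Step 1
Reactants: 1 2-methylcyclohexane-1,3-dione; 2 methyl vinyl ketone (but-3-en-2-one)
Product: 3 2-methyl-2-(3-oxobutyl)cyclohexane-1,3-dione
Conditions: H2O, AcOH (cat.), hydroquinone (cat.), 72–75 °C, 1 h
Reagents that add atoms: none
Why: Michael addition: the acidic 2-methyl-1,3-dione adds as its enol to the unsubstituted β-carbon of the enone under weak acid catalysis and forms the C5–C6 bond that joins the two fragments; the new quaternary carbon is still prochiral, so no stereochemistry is at stake yet.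

Step 2
Reactants: 3 2-methyl-2-(3-oxobutyl)cyclohexane-1,3-dione
Product: 5 (S)-Wieland–Miescher ketone, via bicyclic ketol 4 (not isolated)
Conditions: L-proline (5 mol%), DMSO, 35 °C, 4 d; recrystallisation to ≥99% ee
Reagents that add atoms: none
Why: Hajos–Parrish–Eder–Sauer–Wiechert reaction: the L-proline enamine of the side-chain ketone attacks one of the two enantiotopic ring carbonyls (intramolecular aldol), dehydration gives the enone, and L-proline leads to the (S)-ketone, which fixes C5 with CH3-14 on the β-face as the target needs.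

Step 3
Reactants: 5 (S)-Wieland–Miescher ketone
Product: 6 (S)-Wieland–Miescher ketone C8-dithiolane (enone carbonyl protected; C4 ketone free; C9=C10 kept)
Conditions: HSCH2CH2SH (1.05 equiv), p-TsOH·H2O, AcOH, rt, 5 h
Reagents that add atoms: ethane-1,2-dithiol SCCS
Why: Thioketalisation is selective for the conjugated carbonyl under protic acid (the hindered neopentyl C4 ketone reacts far more slowly), and a dithiolane, unlike a dioxolane, leaves the C9=C10 bond where it is.

Step 4
Reactants: 6 (S)-Wieland–Miescher ketone C8-dithiolane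
Product: 7 C4 enol triflate of 6 (C3=C4–OTf)
Conditions: KN(SiMe3)2, THF, −78 °C; PhNTf2, −78 → 0 °C
Reagents that add atoms: N-phenylbis(trifluoromethanesulfonimide) O=S(=O)(N(c1ccccc1)S(=O)(=O)C(F)(F)F)C(F)(F)F
Why: Enol triflate formation: C5 is quaternary, so the C4 ketone can only enolise toward C3, and O-sulfonylation of the potassium enolate gives a single regioisomer.

Step 5
Reactants: 7 C4 enol triflate of 6
Product: 8 8,8-(ethylenedithio)-11,12,13-trinoreremophila-3,9-diene (5β-CH3)
Conditions: MeMgBr (1.5 equiv), Fe(acac)3 (5 mol%), THF/NMP, −20 → 0 °C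
Reagents that add atoms: methylmagnesium bromide C[Mg]Br
Why: Iron-catalysed Kumada-type cross-coupling of the alkenyl triflate with MeMgBr brings in CH3-15 and fixes the C3=C4 bond regiospecifically; the dithiolane is inert to the Grignard reagent.

Step 6
Reactants: 8 8,8-(ethylenedithio)-11,12,13-trinoreremophila-3,9-diene
Product: 10 8,8-(ethylenedithio)-11,12,13-trinoreremophil-9-en-3α-ol (4β-CH3), via alkylborane 9 (not isolated)
Conditions: BH3·THF (1.1 equiv), THF, 0 °C, 3 h; then NaBO3·4H2O, H2O, rt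
Reagents that add atoms: sodium perborate tetrahydrate [Na+].[O-]OB=O.O.O.O.O
Why: Hydroboration–oxidation: syn addition of H–B from the α-face, opposite the axial CH3-14 on the neighbouring C5, puts boron (then OH, with retention) on C3 and hydrogen on C4, so 3α-OH and 4β-CH3 are set together; the C9=C10 bond should be spared because boron would have to add to the neopentyl C9 beside the spiro dithiolane.

Step 7
Reactants: 10 8,8-(ethylenedithio)-11,12,13-trinoreremophil-9-en-3α-ol
Product: 11 3α-(tert-butyldimethylsilyloxy)-8,8-(ethylenedithio)-11,12,13-trinoreremophil-9-ene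
Conditions: TBSCl, imidazole, DMF, rt
Reagents that add atoms: tert-butyldimethylsilyl chloride CC(C)(C)[Si](C)(C)Cl
Why: Silylation gives a secondary TBS ether that survives every step up to step 16.

Step 8
Reactants: 11 3α-(tert-butyldimethylsilyloxy)-8,8-(ethylenedithio)-11,12,13-trinoreremophil-9-ene
Product: 12 3α-(tert-butyldimethylsilyloxy)-11,12,13-trinoreremophil-9-en-8-one
Conditions: MeI (excess), CaCO3, MeCN/H2O 4:1, 50 °C
Reagents that add atoms: water O
Why: Dethioketalisation by S-methylation and hydrolysis of the allylic sulfonium ion under CaCO3-buffered conditions returns the conjugated enone without touching the silyl ether.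

Step 9
Reactants: 12 3α-(tert-butyldimethylsilyloxy)-11,12,13-trinoreremophil-9-en-8-one
Product: 13 3α-(tert-butyldimethylsilyloxy)-10βH-11,12,13-trinoreremophilan-8-one (cis-fused)
Conditions: H2 (1 atm), 10% Pd/C, EtOAc/pyridine 20:1, rt
Reagents that add atoms: none
Why: Heterogeneous catalytic hydrogenation of 4β,5β-dimethyl-9-en-8-ones of this type delivers hydrogen to the β-face and gives the cis-fused decalone (10β-H), with pyridine reinforcing the cis preference.

Step 10
Reactants: 13 3α-(tert-butyldimethylsilyloxy)-10βH-11,12,13-trinoreremophilan-8-one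
Product: 14 3α-(tert-butyldimethylsilyloxy)-8-(trimethylsilyloxy)-10βH-11,12,13-trinoreremophil-8-ene
Conditions: Me3SiOTf (1.3 equiv), Et3N (2 equiv), CH2Cl2, 0 °C
Reagents that add atoms: trimethylsilyl trifluoromethanesulfonate C[Si](C)(C)OS(=O)(=O)C(F)(F)F
Why: Soft enolisation/silylation: a cis-fused 8-ketone of this type, like a 5β-3-keto steroid, enolises toward the ring-fusion side, so the C8=C9 silyl enol ether forms in preference to the C7=C8 isomer.

Step 11
Reactants: 14 3α-(tert-butyldimethylsilyloxy)-8-(trimethylsilyloxy)-10βH-11,12,13-trinoreremophil-8-ene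
Product: 17 3α-(tert-butyldimethylsilyloxy)-9β-hydroxy-10βH-11,12,13-trinoreremophilan-8-one, via silyloxy epoxide 15 (not isolated), via α-trimethylsilyloxy ketone 16 (not isolated)
Conditions: mCPBA (1.1 equiv), CH2Cl2, −20 → 0 °C; then 1 M aq. citric acid, THF, rt
Reagents that add atoms: 3-chloroperoxybenzoic acid OOC(=O)c1cccc(Cl)c1
Why: Rubottom oxidation: the peracid epoxidises the enol ether from the convex β-face (the α-face lies under the axial C5–C4 bond), and silyl migration then hydrolysis give the 9β-hydroxy ketone, which is also the equatorial, thermodynamically preferred epimer.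

Step 12
Reactants: 17 3α-(tert-butyldimethylsilyloxy)-9β-hydroxy-10βH-11,12,13-trinoreremophilan-8-one
Product: 18 3α-(tert-butyldimethylsilyloxy)-9β-(triethylsilyloxy)-10βH-11,12,13-trinoreremophilan-8-one
Conditions: Et3SiCl, imidazole, DMF, 0 °C
Reagents that add atoms: chlorotriethylsilane CC[Si](CC)(CC)Cl
Why: Silylation protects the α-ketol and makes H-9 kinetically inaccessible in the next step.

Step 13
Reactants: 18 3α-(tert-butyldimethylsilyloxy)-9β-(triethylsilyloxy)-10βH-11,12,13-trinoreremophilan-8-one; 19 acetone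
Product: 21 3α-(tert-butyldimethylsilyloxy)-11-hydroxy-9β-(triethylsilyloxy)-7αH,10βH-eremophilan-8-one, via lithium enolate 20 (not isolated)
Conditions: LiN(iPr)2 (1.1 equiv), THF, −78 °C, 45 min; acetone (3 equiv), −78 °C, 20 min; AcOH, −78 °C
Reagents that add atoms: none
Why: Directed aldol addition: LiN(iPr)2 removes the unhindered α′-proton at C7 (not the methine H-9 next to the silyloxy group), and the enolate adds to acetone from the convex β-face to give the equatorial 7β-(2-hydroxypropan-2-yl) ketone, which is also the more stable C7 epimer.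

Step 14
Reactants: 21 3α-(tert-butyldimethylsilyloxy)-11-hydroxy-9β-(triethylsilyloxy)-7αH,10βH-eremophilan-8-one
Product: 22 3α-(tert-butyldimethylsilyloxy)-9β,11-dihydroxy-7αH,10βH-eremophilan-8-one
Conditions: PPTS (0.2 equiv), MeOH, 0 °C → rt
Reagents that add atoms: none
Why: Acid-catalysed methanolysis cleaves the triethylsilyl ether next to the ketone far faster than the hindered secondary TBS ether, so only O-9 is freed.

Step 15
Reactants: 22 3α-(tert-butyldimethylsilyloxy)-9β,11-dihydroxy-7αH,10βH-eremophilan-8-one; 23 3-methylbut-2-enoic acid (senecioic acid)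
Product: 24 3α-(tert-butyldimethylsilyloxy)-11-hydroxy-9β-(3-methylbut-2-enoyloxy)-7αH,10βH-eremophilan-8-one
Conditions: DCC (1.5 equiv), DMAP (0.2 equiv), CH2Cl2, 0 °C → rt
Reagents that add atoms: none
Why: Steglich esterification acylates only the secondary 9β-hydroxyl (the tertiary C11 carbinol is inert) and, being an O-acylation, retains the C9 configuration.

Step 16
Reactants: 24 3α-(tert-butyldimethylsilyloxy)-11-hydroxy-9β-(3-methylbut-2-enoyloxy)-7αH,10βH-eremophilan-8-one
Product: 25 3α,11-dihydroxy-9β-(3-methylbut-2-enoyloxy)-7αH,10βH-eremophilan-8-one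
Conditions: HF·pyridine, pyridine/THF, 0 °C → rt
Reagents that add atoms: none
Why: Fluoride-mediated desilylation under buffered, non-basic conditions frees O-3 without acyl migration, retro-aldol cleavage or epimerisation.

Step 17
Reactants: 25 3α,11-dihydroxy-9β-(3-methylbut-2-enoyloxy)-7αH,10βH-eremophilan-8-one; 26 angelic acid ((Z)-2-methylbut-2-enoic acid)
Product: 28 3α-angeloyloxy-11-hydroxy-9β-senecioyloxy-7αH,10βH-eremophilan-8-one, via mixed anhydride 27 (not isolated)
Conditions: 26, 2,4,6-trichlorobenzoyl chloride, Et3N, toluene, rt, 2 h; then 25, toluene, 80 °C, 24 h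
Reagents that add atoms: none
Why: Yamaguchi-type mixed-anhydride esterification without a nucleophilic catalyst: the alcohol attacks the unhindered angeloyl carbonyl and the (Z)-alkene does not isomerise to the tiglate; the tertiary hydroxyl does not react.

Step 18
Reactants: 28 3α-angeloyloxy-11-hydroxy-9β-senecioyloxy-7αH,10βH-eremophilan-8-one
Product: 29 3α-angeloyloxy-9β-senecioyloxy-7αH,10βH-eremophil-11-en-8-one (target)
Conditions: Burgess reagent (2 equiv), toluene, 50 °C, 1 h
Reagents that add atoms: none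
Why: Burgess dehydration is a syn (Ei) elimination of the tertiary sulfamate; in the favoured rotamer the C11–O bond is anti to H-7, so only methyl hydrogens are within reach and the isopropenyl group forms under neutral conditions that do not epimerise C7 or move the alkene into conjugation.

**Compound list**
1 | 2-methylcyclohexane-1,3-dione | CC1C(=O)CCCC1=O | starting material
2 | methyl vinyl ketone (but-3-en-2-one) | C=CC(C)=O | starting material
3 | 2-methyl-2-(3-oxobutyl)cyclohexane-1,3-dione | CC(=O)CCC1(C)C(=O)CCCC1=O | intermediate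
4 | (4aS,8aS)-4a-hydroxy-8a-methyloctahydronaphthalene-1,6-dione (cis-fused ketol, formed in situ) | C[C@]12CCC(=O)C[C@@]1(O)CCCC2=O | intermediate
5 | (S)-Wieland–Miescher ketone, (S)-8a-methyl-3,4,8,8a-tetrahydronaphthalene-1,6(2H,7H)-dione | C[C@]12CCC(=O)C=C1CCCC2=O | intermediate
6 | (S)-Wieland–Miescher ketone C8-dithiolane (C4 ketone free, C9=C10) | C1C[C@@]2(C)C(CCCC2=O)=CC13SCCS3 | intermediate
7 | C4 enol triflate of 6 (C3=C4–OTf, C9=C10, C8 dithiolane) | C1C[C@@]2(C)C(CCC=C2OS(=O)(=O)C(F)(F)F)=CC13SCCS3 | intermediate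
8 | 8,8-(ethylenedithio)-11,12,13-trinoreremophila-3,9-diene (5β-CH3) | C1C[C@@]2(C)C(CCC=C2C)=CC13SCCS3 | intermediate
9 | 3α-boryl-4β-methyl alkylborane from 8 (formed in situ) | C1C[C@@]2(C)C(CC[C@@H](B)[C@@H]2C)=CC13SCCS3 | intermediate
10 | 8,8-(ethylenedithio)-11,12,13-trinoreremophil-9-en-3α-ol (4β-CH3, 5β-CH3) | C1C[C@@]2(C)C(CC[C@@H](O)[C@@H]2C)=CC13SCCS3 | intermediate
11 | 3α-(tert-butyldimethylsilyloxy)-8,8-(ethylenedithio)-11,12,13-trinoreremophil-9-ene | C1C[C@@]2(C)C(CC[C@@H](O[Si](C)(C)C(C)(C)C)[C@@H]2C)=CC13SCCS3 | intermediate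
12 | 3α-(tert-butyldimethylsilyloxy)-11,12,13-trinoreremophil-9-en-8-one | C1C[C@@]2(C)C(CC[C@@H](O[Si](C)(C)C(C)(C)C)[C@@H]2C)=CC1=O | intermediate
13 | 3α-(tert-butyldimethylsilyloxy)-10βH-11,12,13-trinoreremophilan-8-one (cis-fused) | C1C[C@@]2(C)[C@H](CC[C@@H](O[Si](C)(C)C(C)(C)C)[C@@H]2C)CC1=O | intermediate
14 | 3α-(tert-butyldimethylsilyloxy)-8-(trimethylsilyloxy)-10βH-11,12,13-trinoreremophil-8-ene | C1C[C@@]2(C)[C@H](CC[C@@H](O[Si](C)(C)C(C)(C)C)[C@@H]2C)C=C1O[Si](C)(C)C | intermediate
15 | 8β,9β-epoxide of 14 (silyloxy epoxide, formed in situ) | C1C[C@@]2(C)[C@H](CC[C@@H](O[Si](C)(C)C(C)(C)C)[C@@H]2C)[C@H]3O[C@@]13O[Si](C)(C)C | intermediate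
16 | 3α-(tert-butyldimethylsilyloxy)-9β-(trimethylsilyloxy)-10βH-11,12,13-trinoreremophilan-8-one (formed in situ) | C1C[C@@]2(C)[C@H](CC[C@@H](O[Si](C)(C)C(C)(C)C)[C@@H]2C)[C@@H](O[Si](C)(C)C)C1=O | intermediate
17 | 3α-(tert-butyldimethylsilyloxy)-9β-hydroxy-10βH-11,12,13-trinoreremophilan-8-one | C1C[C@@]2(C)[C@H](CC[C@@H](O[Si](C)(C)C(C)(C)C)[C@@H]2C)[C@@H](O)C1=O | intermediate
18 | 3α-(tert-butyldimethylsilyloxy)-9β-(triethylsilyloxy)-10βH-11,12,13-trinoreremophilan-8-one | C1C[C@@]2(C)[C@H](CC[C@@H](O[Si](C)(C)C(C)(C)C)[C@@H]2C)[C@@H](O[Si](CC)(CC)CC)C1=O | intermediate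
19 | acetone | CC(C)=O | starting material
20 | lithium C7=C8 enolate of 18 (formed in situ) | [Li]OC1=CC[C@@]2(C)[C@H](CC[C@@H](O[Si](C)(C)C(C)(C)C)[C@@H]2C)[C@H]1O[Si](CC)(CC)CC | intermediate
21 | 3α-(tert-butyldimethylsilyloxy)-11-hydroxy-9β-(triethylsilyloxy)-7αH,10βH-eremophilan-8-one | CC(C)(O)[C@H]1C[C@@]2(C)[C@H](CC[C@@H](O[Si](C)(C)C(C)(C)C)[C@@H]2C)[C@@H](O[Si](CC)(CC)CC)C1=O | intermediate
22 | 3α-(tert-butyldimethylsilyloxy)-9β,11-dihydroxy-7αH,10βH-eremophilan-8-one | CC(C)(O)[C@H]1C[C@@]2(C)[C@H](CC[C@@H](O[Si](C)(C)C(C)(C)C)[C@@H]2C)[C@@H](O)C1=O | intermediate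
23 | 3-methylbut-2-enoic acid (senecioic acid) | CC(C)=CC(=O)O | starting material
24 | 3α-(tert-butyldimethylsilyloxy)-11-hydroxy-9β-(3-methylbut-2-enoyloxy)-7αH,10βH-eremophilan-8-one | CC(C)(O)[C@H]1C[C@@]2(C)[C@H](CC[C@@H](O[Si](C)(C)C(C)(C)C)[C@@H]2C)[C@@H](OC(=O)C=C(C)C)C1=O | intermediate
25 | 3α,11-dihydroxy-9β-(3-methylbut-2-enoyloxy)-7αH,10βH-eremophilan-8-one | CC(C)(O)[C@H]1C[C@@]2(C)[C@H](CC[C@@H](O)[C@@H]2C)[C@@H](OC(=O)C=C(C)C)C1=O | intermediate
26 | angelic acid, (Z)-2-methylbut-2-enoic acid | C/C=C(/C)C(=O)O | starting material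
27 | angelic 2,4,6-trichlorobenzoic anhydride (formed in situ) | C/C=C(/C)C(=O)OC(=O)c1c(Cl)cc(Cl)cc1Cl | intermediate
28 | 3α-angeloyloxy-11-hydroxy-9β-senecioyloxy-7αH,10βH-eremophilan-8-one | CC(C)(O)[C@H]1C[C@@]2(C)[C@H](CC[C@@H](OC(=O)/C(C)=C\C)[C@@H]2C)[C@@H](OC(=O)C=C(C)C)C1=O | intermediate
29 | 3α-angeloyloxy-9β-senecioyloxy-7αH,10βH-eremophil-11-en-8-one, (3R,4R,5R,7R,9R,10S) | C=C(C)[C@H]1C[C@@]2(C)[C@H](CC[C@@H](OC(=O)/C(C)=C\C)[C@@H]2C)[C@@H](OC(=O)C=C(C)C)C1=O | target

**Totals**
Total step count: 18. Longest linear sequence: 18 steps (1 → 29; compounds 2, 19, 23 and 26 are bought and enter directly).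

**Three steps most likely to fail**

Step 6 (hydroboration must choose C3=C4 over C9=C10 and tolerate sulfur).

Step 10 (enolisation toward C9 and not C7; it decides steps 11–13).

Step 18 (isopropenyl versus the conjugated isopropylidene isomer). Fallback: form the alkene by a regiospecific elimination that cannot involve H-7. Setting out from 18, the lithium enolate 20 is added at −78 °C to 1-(phenylselanyl)propan-2-one F1 (made from chloroacetone, PhSeSePh and NaBH4) to give the β-hydroxy selenide F2 (both C11 epimers, of no consequence). PPTS/MeOH gives the 9β-alcohol F3, DCC/DMAP with 23 gives the senecioate F4, HF·pyridine gives the 3α-alcohol F5, and the mixed anhydride 27 gives the angelate F6. MsCl/Et3N in CH2Cl2 at 0 °C then activates the tertiary hydroxyl and selenium leaves with it (Reich–Krief β-hydroxy selenide elimination); this can only form the C11=C12 bond and gives the target 29.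

**Further compounds**
F1 | step 18 | 1-(phenylselanyl)propan-2-one | CC(=O)C[Se]c1ccccc1
F2 | step 18 | 3α-(tert-butyldimethylsilyloxy)-11-hydroxy-12-(phenylselanyl)-9β-(triethylsilyloxy)-7αH,10βH-eremophilan-8-one (C11 epimers) | CC(O)(C[Se]c1ccccc1)[C@H]1C[C@@]2(C)[C@H](CC[C@@H](O[Si](C)(C)C(C)(C)C)[C@@H]2C)[C@@H](O[Si](CC)(CC)CC)C1=O
F3 | step 18 | 3α-(tert-butyldimethylsilyloxy)-9β,11-dihydroxy-12-(phenylselanyl)-7αH,10βH-eremophilan-8-one | CC(O)(C[Se]c1ccccc1)[C@H]1C[C@@]2(C)[C@H](CC[C@@H](O[Si](C)(C)C(C)(C)C)[C@@H]2C)[C@@H](O)C1=O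
F4 | step 18 | 3α-(tert-butyldimethylsilyloxy)-11-hydroxy-12-(phenylselanyl)-9β-senecioyloxy-7αH,10βH-eremophilan-8-one | CC(O)(C[Se]c1ccccc1)[C@H]1C[C@@]2(C)[C@H](CC[C@@H](O[Si](C)(C)C(C)(C)C)[C@@H]2C)[C@@H](OC(=O)C=C(C)C)C1=O
F5 | step 18 | 3α,11-dihydroxy-12-(phenylselanyl)-9β-senecioyloxy-7αH,10βH-eremophilan-8-one | CC(O)(C[Se]c1ccccc1)[C@H]1C[C@@]2(C)[C@H](CC[C@@H](O)[C@@H]2C)[C@@H](OC(=O)C=C(C)C)C1=O
F6 | step 18 | 3α-angeloyloxy-11-hydroxy-12-(phenylselanyl)-9β-senecioyloxy-7αH,10βH-eremophilan-8-one | CC(O)(C[Se]c1ccccc1)[C@H]1C[C@@]2(C)[C@H](CC[C@@H](OC(=O)/C(C)=C\C)[C@@H]2C)[C@@H](OC(=O)C=C(C)C)C1=O
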